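The pyranone ring C is opened at C2–C3 and at O1–C8a, so that both C2 and O1 come from one molecule of formaldehyde. The key step exploits the C4 ketone twice: it acidifies C3 (as an α-aryl β-keto allyl ester) for a formaldehyde aldol, and it activates the ortho carbon C8a of ring A, which carries fluoride, for ring closure by SNAr of the new alkoxide. The precursor is therefore an open-chain allyl 2-aryl-3-(2-fluoro-4,6-bis(MOM-oxy)phenyl)-3-oxopropanoate. The temporary C3 ester blocks dehydration and over-hydroxymethylation and is then excised by Pd-catalysed enantioselective decarboxylative protonation, which sets the labile (3S) centre under non-basic conditions.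

Key step: step 10

Remarks on the chemistry:
- Paraformaldehyde is counted as monomeric formaldehyde (17).
- Assumption: the (R)-PHOX ligand with Meldrum's acid is taken to deliver the (3S) product. If the sense of induction on this substrate is the opposite, the (S)-ligand is used in the same step.
- Abbreviations: MOM = CH2OCH3; geranyl = (2E)-3,7-dimethylocta-2,6-dien-1-yl; Ar* = 3-geranyl-4-methoxy-2-(methoxymethoxy)phenyl.

Step 1
Reactants: 1 3-methoxyphenol
Product: 2 1-methoxy-3-(methoxymethoxy)benzene
Conditions: NaH, MOMCl, DMF, 0 °C → rt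
Reagents that add atoms: chloromethyl methyl ether (MOMCl), COCCl
Why: Williamson O-alkylation of the sodium phenoxide; the MOM ether is the protecting group and also the director for the two metalations that follow.

Step 2
Reactants: 2 1-methoxy-3-(methoxymethoxy)benzene; 3 geranyl bromide
Product: 5 2-geranyl-1-methoxy-3-(methoxymethoxy)benzene, via aryllithium 4 (not isolated)
Conditions: n-BuLi, THF, 0 °C → rt; CuI (10 mol%), then 3, −78 °C → rt
Reagents that add atoms: none
Why: Directed ortho-metalation should occur at the position flanked by OMOM and OMe, and copper-catalysed SN2 coupling with the primary allylic bromide should keep the 2E geometry.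

Step 3
Reactants: 5 2-geranyl-1-methoxy-3-(methoxymethoxy)benzene
Product: 7 2-(3-geranyl-4-methoxy-2-(methoxymethoxy)phenyl)ethan-1-ol, via aryllithium 6 (not isolated)
Conditions: n-BuLi, TMEDA, THF, −20 → 0 °C; ethylene oxide (THF solution), −78 °C → rt; H2O
Reagents that add atoms: ethylene oxide (oxirane), C1CO1
Why: A second directed ortho-metalation, steered by the stronger OMOM director to the only free position ortho to it (coordination-driven ring lithiation should outrun deprotonation of the geranyl CH2), is followed by epoxide opening by the aryllithium.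

Step 4
Reactants: 7 2-(Ar*)ethan-1-ol
Product: 8 2-(Ar*)acetic acid
Conditions: TEMPO (20 mol%), PhI(OAc)2 (2.2 equiv), MeCN/H2O 1:1, rt
Reagents that add atoms: water, O
Why: Oxoammonium (TEMPO/BAIB) oxidation takes the primary alcohol through the aldehyde hydrate to the acid and should leave trisubstituted alkenes and MOM ethers untouched.

Step 5
Reactants: 8 2-(Ar*)acetic acid
Product: 9 allyl 2-(Ar*)acetate
Conditions: allyl bromide, K2CO3, DMF, rt
Reagents that add atoms: allyl bromide, C=CCBr
Why: SN2 O-alkylation of the carboxylate installs the allyl ester that later serves as the handle for the decarboxylative protonation.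

Step 6
Reactants: 10 5-fluorobenzene-1,3-diol (5-fluororesorcinol)
Product: 12 2-fluoro-4,6-dihydroxybenzaldehyde, via iminium salt 11 (not isolated)
Conditions: POCl3, DMF, MeCN, 0 °C → rt; then H2O, 50 °C
Reagents that add atoms: N,N-dimethylformamide, CN(C)C=O; water, O
Why: Vilsmeier–Haack formylation of a resorcinol should go para to one OH and ortho to the other (as with resorcinol and orcinol), i.e. next to fluorine; the minor isomer formylated between the two OH groups would be separated.

Step 7
Reactants: 12 2-fluoro-4,6-dihydroxybenzaldehyde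
Product: 13 2-fluoro-4,6-bis(methoxymethoxy)benzaldehyde
Conditions: NaH (2.4 equiv), MOMCl (2.4 equiv), DMF, 0 °C → rt
Reagents that add atoms: chloromethyl methyl ether (MOMCl), COCCl
Why: Williamson O-alkylation of the bis-phenoxide; the strong base is chosen so that the hydrogen-bonded ortho OH is also protected.

Step 8
Reactants: 9 allyl 2-(Ar*)acetate; 13 2-fluoro-4,6-bis(methoxymethoxy)benzaldehyde
Product: 15 allyl 3-[2-fluoro-4,6-bis(methoxymethoxy)phenyl]-3-hydroxy-2-(Ar*)propanoate (racemic, mixture of diastereomers), via lithium enolate 14 (not isolated)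
Conditions: LDA, THF, −78 °C; then 13, −78 °C; AcOH quench at −78 °C
Reagents that add atoms: none
Why: Aldol addition of the lithium ester enolate to a non-enolisable aldehyde, quenched cold to avoid retro-aldol and Ireland–Claisen pathways; the two new stereocentres are inconsequential because both are erased in steps 9–11.

Step 9
Reactants: 15 β-hydroxy ester
Product: 16 allyl 3-[2-fluoro-4,6-bis(methoxymethoxy)phenyl]-3-oxo-2-(Ar*)propanoate (racemic)
Conditions: Dess–Martin periodinane, CH2Cl2, 0 °C → rt
Reagents that add atoms: none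
Why: Dess–Martin oxidation of the benzylic secondary alcohol gives the β-keto ester under conditions that spare alkenes, MOM ethers and the allyl ester.

Step 10
Reactants: 16 β-keto allyl ester; 17 paraformaldehyde (formaldehyde)
Product: 19 allyl (±)-3-(Ar*)-5,7-bis(methoxymethoxy)-4-oxochromane-3-carboxylate, via hydroxymethyl adduct 18 (not isolated)
Conditions: (CH2O)n (3 equiv), Cs2CO3 (1.5 equiv), DMF, rt → 50 °C
Reagents that add atoms: none
Why: Cs2CO3 removes the only acidic C–H of 16 (C3, flanked by ketone, ester and aryl group) and the enolate adds to monomeric formaldehyde (aldol hydroxymethylation) to give alkoxide 18, whose oxygen then displaces fluoride from C8a of ring A by addition–elimination through a Meisenheimer intermediate stabilised by the ortho C4 ketone. Both halves are known reaction types on these substrate classes (hydroxymethylation of α-substituted β-keto esters with formaldehyde; chromanone formation from 2-fluoroaryl β-hydroxy ketones by intramolecular SNAr), run here as an aldol/SNAr domino. The pyranone ring is closed by six-membered intramolecular SNAr at the ring-A sp2 carbon, formally 6-endo with respect to the C8a=C4a–C4=O acceptor system, and the forming ring pulls the ketone into the plane of ring A, which is what the activation needs. The new quaternary C3 centre forms as a racemate and needs no control, because step 11 erases and re-sets it. The step needs the alkoxide to win over the delocalised ester-enolate oxygen (which would give a 2-allyloxyisoflavone) and over retro-Claisen cleavage; the higher nucleophilicity of the primary alkoxide, excess formaldehyde that holds the enolate as aldolate, and a mild carbonate base should secure this, while the quaternary C3 rules out dehydration and a second hydroxymethylation. Fluoride is the only leaving group, and both OMOM groups are meta to it, so they do not deactivate the ipso carbon.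

Step 11
Reactants: 19 allyl (±)-3-(Ar*)-5,7-bis(methoxymethoxy)-4-oxochromane-3-carboxylate
Product: 21 (3S)-3-(Ar*)-5,7-bis(methoxymethoxy)chroman-4-one, via palladium enolate 20 (not isolated)
Conditions: Pd(OAc)2 (10 mol%), (R)-(CF3)3-t-BuPHOX (12.5 mol%), Meldrum's acid (2.5 equiv), 1,4-dioxane, 40 °C
Reagents that add atoms: none
Why: Pd(0) ionises the allyl ester, loss of CO2 gives the PHOX-bound palladium enolate 20, and Meldrum's acid protonates C3 on the face left open by the chiral ligand (catalyst control; Pd-catalysed decarboxylative asymmetric protonation, known for α-aryl β-keto allyl esters including 3-arylchroman-4-ones), under weakly acidic conditions that should not epimerise the new C3–H centre or touch the geranyl alkenes and MOM ethers.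

Step 12
Reactants: 21 (3S)-3-(Ar*)-5,7-bis(methoxymethoxy)chroman-4-one
Product: 22 (3S)-3-(3-geranyl-2-hydroxy-4-methoxyphenyl)-5,7-dihydroxychroman-4-one (target)
Conditions: aq. HCl (3 M)/MeOH 1:10, 0 °C → rt
Reagents that add atoms: none
Why: Acid-catalysed acetal exchange removes the three MOM ethers as dimethoxymethane; dilute acid at or below room temperature is chosen to stay below the threshold for enolisation at C3 and for cyclisation of the geranyl chain onto the 2'-OH, and the reaction itself does not touch C3.

Compound list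

1 | 3-methoxyphenol | COc1cccc(O)c1 | starting material
2 | 1-methoxy-3-(methoxymethoxy)benzene | COCOc1cccc(OC)c1 | intermediate
3 | geranyl bromide, (2E)-1-bromo-3,7-dimethylocta-2,6-diene | BrC/C=C(\C)CCC=C(C)C | starting material
4 | [2-methoxy-6-(methoxymethoxy)phenyl]lithium | COCOc1cccc(OC)c1[Li] | intermediate
5 | 2-[(2E)-3,7-dimethylocta-2,6-dien-1-yl]-1-methoxy-3-(methoxymethoxy)benzene | COCOc1cccc(OC)c1C/C=C(\C)CCC=C(C)C | intermediate
6 | [3-geranyl-4-methoxy-2-(methoxymethoxy)phenyl]lithium | COCOc1c([Li])ccc(OC)c1C/C=C(\C)CCC=C(C)C | intermediate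
7 | 2-{3-[(2E)-3,7-dimethylocta-2,6-dien-1-yl]-4-methoxy-2-(methoxymethoxy)phenyl}ethan-1-ol | COCOc1c(CCO)ccc(OC)c1C/C=C(\C)CCC=C(C)C | intermediate
8 | 2-{3-[(2E)-3,7-dimethylocta-2,6-dien-1-yl]-4-methoxy-2-(methoxymethoxy)phenyl}acetic acid | COCOc1c(CC(=O)O)ccc(OC)c1C/C=C(\C)CCC=C(C)C | intermediate
9 | prop-2-en-1-yl 2-{3-[(2E)-3,7-dimethylocta-2,6-dien-1-yl]-4-methoxy-2-(methoxymethoxy)phenyl}acetate | COCOc1c(CC(=O)OCC=C)ccc(OC)c1C/C=C(\C)CCC=C(C)C | intermediate
10 | 5-fluorobenzene-1,3-diol | Oc1cc(O)cc(F)c1 | starting material
11 | N-[(2-fluoro-4,6-dihydroxyphenyl)methylidene]-N-methylmethanaminium chloride | C[N+](C)=Cc1c(O)cc(O)cc1F.[Cl-] | intermediate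
12 | 2-fluoro-4,6-dihydroxybenzaldehyde | O=Cc1c(O)cc(O)cc1F | intermediate
13 | 2-fluoro-4,6-bis(methoxymethoxy)benzaldehyde | COCOc1cc(F)c(C=O)c(OCOC)c1 | intermediate
14 | lithium enolate of 9 | C=CCOC(O[Li])=Cc1ccc(OC)c(C/C=C(\C)CCC=C(C)C)c1OCOC | intermediate
15 | prop-2-en-1-yl 3-[2-fluoro-4,6-bis(methoxymethoxy)phenyl]-3-hydroxy-2-{3-[(2E)-3,7-dimethylocta-2,6-dien-1-yl]-4-methoxy-2-(methoxymethoxy)phenyl}propanoate (racemic, diastereomer mixture) | C=CCOC(=O)C(c1ccc(OC)c(C/C=C(\C)CCC=C(C)C)c1OCOC)C(O)c1c(F)cc(OCOC)cc1OCOC | intermediate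
16 | prop-2-en-1-yl 3-[2-fluoro-4,6-bis(methoxymethoxy)phenyl]-3-oxo-2-{3-[(2E)-3,7-dimethylocta-2,6-dien-1-yl]-4-methoxy-2-(methoxymethoxy)phenyl}propanoate (racemic) | C=CCOC(=O)C(c1ccc(OC)c(C/C=C(\C)CCC=C(C)C)c1OCOC)C(=O)c1c(F)cc(OCOC)cc1OCOC | intermediate
17 | paraformaldehyde (as formaldehyde) | C=O | starting material
18 | prop-2-en-1-yl 3-[2-fluoro-4,6-bis(methoxymethoxy)phenyl]-2-(hydroxymethyl)-3-oxo-2-{3-[(2E)-3,7-dimethylocta-2,6-dien-1-yl]-4-methoxy-2-(methoxymethoxy)phenyl}propanoate (formed as its caesium alkoxide, racemic) | C=CCOC(=O)C(CO)(c1ccc(OC)c(C/C=C(\C)CCC=C(C)C)c1OCOC)C(=O)c1c(F)cc(OCOC)cc1OCOC | intermediate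
19 | prop-2-en-1-yl (±)-3-{3-[(2E)-3,7-dimethylocta-2,6-dien-1-yl]-4-methoxy-2-(methoxymethoxy)phenyl}-5,7-bis(methoxymethoxy)-4-oxo-3,4-dihydro-2H-chromene-3-carboxylate | C=CCOC(=O)C1(c2ccc(OC)c(C/C=C(\C)CCC=C(C)C)c2OCOC)COc2cc(OCOC)cc(OCOC)c2C1=O | intermediate
20 | palladium-bound C3–C4 enolate of 21 (drawn as the free enol) | COCOc1cc(OCOC)c2c(c1)OCC(c1ccc(OC)c(C/C=C(\C)CCC=C(C)C)c1OCOC)=C2O | intermediate
21 | (3S)-3-{3-[(2E)-3,7-dimethylocta-2,6-dien-1-yl]-4-methoxy-2-(methoxymethoxy)phenyl}-5,7-bis(methoxymethoxy)-2,3-dihydro-4H-chromen-4-one | COc1ccc([C@H]2COc3cc(OCOC)cc(OCOC)c3C2=O)c(OCOC)c1C/C=C(\C)CCC=C(C)C | intermediate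
22 | (3S)-3-{3-[(2E)-3,7-dimethylocta-2,6-dien-1-yl]-2-hydroxy-4-methoxyphenyl}-5,7-dihydroxy-2,3-dihydro-4H-chromen-4-one | COc1ccc([C@H]2COc3cc(O)cc(O)c3C2=O)c(O)c1C/C=C(\C)CCC=C(C)C | target

Total step count: 12. Longest linear sequence: 10 steps (steps 1–5, then 8–12); the ring-A branch (steps 6–7) joins at step 8.

Steps most likely to fail

1. Step 10. The alkoxide may close the ring too slowly on the electron-rich, twisted aryl ketone, so that retro-aldol, retro-Claisen cleavage of the non-enolisable β-keto ester, or O-arylation by the ester enolate take over. Fallback: the ester is removed first. Compound 16 with Pd(PPh3)4 and morpholine (THF, rt; deallylation, then decarboxylation) should give the fluoro deoxybenzoin F1. With paraformaldehyde and K2CO3 in DMF, F1 should undergo the aldol/SNAr closure on a less hindered ketone enolate that has no cleavable β-keto ester, giving the racemic isoflavanone F2. O-acylation of its potassium enolate (KHMDS, allyl chloroformate, THF, −78 °C) should give the allyl enol carbonate F3. Under the conditions of step 11, F3 should pass through the same palladium enolate and return to the route at 21.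

2. Step 11. Facial discrimination in the protonation of the palladium enolate may be poor for this mono-ortho-substituted aryl group, giving low ee. Fallback: the scalemic 21 is subjected to asymmetric transfer hydrogenation with dynamic kinetic resolution [RuCl(p-cymene)((S,S)-TsDPEN), HCO2H/Et3N, rt]. C3 epimerises through the enol under these conditions while the catalyst reduces one enantiomer cis-selectively, which is expected to give the cis-(3S,4S)-isoflavan-4-ol F4. Dess–Martin oxidation (CH2Cl2, 0 °C, no base) then returns 21 with C3 fixed.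

3. Step 12. Acid-catalysed enolisation may erode the C3 configuration while three MOM groups are removed (with acid-induced cyclisation of the geranyl chain onto the 2'-OH as a lesser risk). Fallback: the deprotection is moved ahead of the stereo-setting step. Compound 19, whose quaternary C3 cannot epimerise, is treated with catalytic HCl in allyl alcohol (rt; in this solvent any transesterification or transient lactonisation by the 2'-OH leads back to the allyl ester) to give the triphenol allyl ester F5. The Pd-catalysed decarboxylative protonation of step 11 is then the last operation and gives 22 directly, so the C3–H centre never meets acid. Whether the free phenols compete with Meldrum's acid as proton donors would have to be tested.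

Further compounds

F1 | step 10 | 1-[2-fluoro-4,6-bis(methoxymethoxy)phenyl]-2-{3-[(2E)-3,7-dimethylocta-2,6-dien-1-yl]-4-methoxy-2-(methoxymethoxy)phenyl}ethan-1-one | COCOc1cc(F)c(C(=O)Cc2ccc(OC)c(C/C=C(\C)CCC=C(C)C)c2OCOC)c(OCOC)c1
F2 | step 10 | (±)-3-{3-[(2E)-3,7-dimethylocta-2,6-dien-1-yl]-4-methoxy-2-(methoxymethoxy)phenyl}-5,7-bis(methoxymethoxy)-2,3-dihydro-4H-chromen-4-one | COc1ccc(C2COc3cc(OCOC)cc(OCOC)c3C2=O)c(OCOC)c1C/C=C(\C)CCC=C(C)C
F3 | step 10 | 3-{3-[(2E)-3,7-dimethylocta-2,6-dien-1-yl]-4-methoxy-2-(methoxymethoxy)phenyl}-5,7-bis(methoxymethoxy)-2H-chromen-4-yl prop-2-en-1-yl carbonate | C=CCOC(=O)OC1=C(c2ccc(OC)c(C/C=C(\C)CCC=C(C)C)c2OCOC)COc2cc(OCOC)cc(OCOC)c12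
F4 | step 11 | (3S,4S)-3-{3-[(2E)-3,7-dimethylocta-2,6-dien-1-yl]-4-methoxy-2-(methoxymethoxy)phenyl}-5,7-bis(methoxymethoxy)-3,4-dihydro-2H-chromen-4-ol (cis) | COc1ccc([C@H]2COc3cc(OCOC)cc(OCOC)c3[C@H]2O)c(OCOC)c1C/C=C(\C)CCC=C(C)C
F5 | step 12 | prop-2-en-1-yl (±)-3-{3-[(2E)-3,7-dimethylocta-2,6-dien-1-yl]-2-hydroxy-4-methoxyphenyl}-5,7-dihydroxy-4-oxo-3,4-dihydro-2H-chromene-3-carboxylate | C=CCOC(=O)C1(c2ccc(OC)c(C/C=C(\C)CCC=C(C)C)c2O)COc2cc(O)cc(O)c2C1=O
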